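In a one-step world free monomer goes into chains and stays there, and a percentage is the number to watch. In the closed flasks below the percentage misleads you.

| setting | birch | oak | Thursday's | Tuesday's |
|---|---|---|---|---|
| free monomer | 8.7 mM | 16 mM | 20 mM | 12 mM |
| protic impurity | 2 mM | 2 mM | 2.00 mM | 2.00 mM |
| initiator | 1.1 mM | 1.1 mM | 1.1 mM | 1.1 mM |
| remark | run made earlier | run made earlier |  |  |
| time |  |  | 50 h | 50 h |

| run | time / h | monomer in chains / % |
|---|---|---|
| birch | 3.00 | 73 |
| birch | 5.00 | 73 |
| birch | 10.0 | 67 |
| birch | 20.0 | 67 |
| birch | 40.0 | 61 |
| oak | 8.00 | 83 |
| oak | 15.0 | 81 |
| oak | 20.0 | 81 |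
| oak | 30.0 | 78 |
| oak | 40.0 | 78 |

(readings scatter by 1.5 percentage points)

1. which of the two ends with the longer chains by the average number of monomer units in a chain (chains begun, living or dead) ("neither" if they lie within 10 %) (Thursday's / Tuesday's / neither)
2. average number of monomer units in a chain (chains begun, living or dead) at the end, Thursday's
3. average number of monomer units in a chain (chains begun, living or dead) at the end, Tuesday's

- the average divides the monomer in chains by the number of chains begun, living and dead together
- reactions considered so far: free monomer + initiator -> living end + monomer in chains; monomer in chains + living end -> free monomer + living end; protic impurity + free monomer -> quenched substrate; free monomer + living end -> monomer in chains + living end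
- the earlier runs do not show the number of chains; that part of a forecast is a guess

Birch and oak carried the same initiator and the same protic impurity, yet at 40.0 h birch has 39.0 % of its charge outside chains and oak 22.0 %. Reckon in concentration instead, charge minus monomer in chains:

birch: 8.7 mM − 5.31 mM = 3.39 mM

oak: 16 mM − 12.5 mM = 3.52 mM

The two agree as far as a scatter of 1.5 percentage points lets you tell. Call this difference the remainder, about 3.46 mM. Take the step between free monomer and chains as fast: it leaves [free monomer] at its equilibrium concentration, and the remainder is that plus what the protic impurity has drawn off. Oak reads 78 % at 30.0 h and 78 % at 40.0 h, level within the scatter, so as an estimate I hold the remainder to the end. The runs show no chain count, so I guess one chain per initiator: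

Thursday's: (20 mM − 3.46 mM) / 1.1 mM = 15.0

Tuesday's: (12 mM − 3.46 mM) / 1.1 mM = 7.77

Thursday's chains come out twice as long as Tuesday's, on a charge 1.67 times as large.

The forecast names Thursday's, with 15 (13.8 to 20) and 7.7 (7 to 10.5), and warns: “The chain count is a guess”. The simulation gives Thursday's, with 15.2 and 7.90.

    free monomer + initiator → living end + monomer in chains (k = 213 M⁻¹ h⁻¹)
    monomer in chains + living end → free monomer + living end, rate k2*[living end] as long as [monomer in chains] is above zero (k = 8.13 h⁻¹)
    protic impurity + free monomer → quenched substrate (k = 74.5 M⁻¹ h⁻¹)
    free monomer + living end → monomer in chains + living end, rate k4*[living end]*[free monomer] (k = 6170 M⁻¹ h⁻¹)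

Those lengths, at one chain per initiator, leave a remainder of 3.28 mM in Thursday's and 3.31 mM in Tuesday's, and for Thursday's recipe with 50 mM of free monomer instead the rule with 3.46 mM gives 42.3 against a simulated 42.4. In Thursday's at 50.0 h, free monomer has a half-life of 0.10 h by the step into chains, against 7.1 h for protic impurity by quenching. There Thursday's holds free monomer at 6.59 % and quenched substrate at 9.95 % of the charge, with 0.49 % of the protic impurity left.

(The readings were computed for substances that don't exist; noise was put on by code.)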